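**Retrosynthetic overview**
1. Target 21 comes from flavone 16 by changes at oxygen only: C3 hydroxylation, 3-O-methylation, chelation-directed 5-O-demethylation, then hydrogenolysis of two benzyl ethers.
2. Flavone 16 comes from 2'-hydroxychalcone 14 by O1–C2 closure and dehydrogenation with I2/DMSO. Algar–Flynn–Oyamada oxidation is avoided because 6'-alkoxychalcones tend to give aurones.
3. Chalcone 14 comes from ketone 10 (ring A) and aldehyde 12 (ring B). A Claisen–Schmidt aldol condensation forms the future C2–C3 bond.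
4. Ketone 10 comes from 2,3,4-trimethoxybenzaldehyde 1 by two Baeyer–Villiger oxygenations, one ortho-lithiation/formylation and a Fries acylation. Aldehyde 12 comes from 2,4-dihydroxybenzaldehyde 11.
5. Ring order: rings A and B are bought as benzenes, and ring C is the only ring formed (step 8).

Assumption: the target has no stereocentre and is achiral, so there is no enantiomer to control. The only lasting stereodescriptor in the route is the E double bond of chalcone 14.

**Step 1**
Reactants: 1 2,3,4-trimethoxybenzaldehyde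
Product: 3 2,3,4-trimethoxyphenol, via 2,3,4-trimethoxyphenyl formate 2 (not isolated)
Conditions: mCPBA (1.3 equiv), CH2Cl2, 0 °C to rt, 16 h; then 2 M aq NaOH, MeOH, rt, 1 h; 2 M HCl
Reagents that add atoms: mCPBA (3-chloroperoxybenzoic acid), O=C(OO)c1cccc(Cl)c1
Why: Baeyer–Villiger oxidation, in which the electron-rich aryl group (ortho and para OMe) migrates in preference to H and the formate is then saponified; no stereocentre is formed.

**Step 2**
Reactants: 3 2,3,4-trimethoxyphenol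
Product: 4 1,2,3,4-tetramethoxybenzene
Conditions: MeI (1.5 equiv), K2CO3 (2 equiv), acetone, reflux, 8 h
Reagents that add atoms: iodomethane, CI
Why: Williamson ether synthesis (SN2 of the phenoxide on MeI) with no competing nucleophile in the molecule.

**Step 3**
Reactants: 4 1,2,3,4-tetramethoxybenzene
Product: 6 2,3,4,5-tetramethoxybenzaldehyde, via 2,3,4,5-tetramethoxyphenyllithium 5 (not isolated)
Conditions: n-BuLi (1.2 equiv), TMEDA (1.2 equiv), THF, 0 °C, 2 h; DMF (2 equiv), 0 °C to rt; 1 M HCl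
Reagents that add atoms: N,N-dimethylformamide, CN(C)C=O
Why: Directed ortho-metalation followed by formylation; the two ring C–H positions are symmetry-equivalent and each lies ortho to OMe, so only one regioisomer can form.

**Step 4**
Reactants: 6 2,3,4,5-tetramethoxybenzaldehyde
Product: 8 2,3,4,5-tetramethoxyphenol, via 2,3,4,5-tetramethoxyphenyl formate 7 (not isolated)
Conditions: mCPBA (1.3 equiv), CH2Cl2, 0 °C to rt, 16 h; then 2 M aq NaOH, MeOH, N2, 0 °C, 30 min; 2 M HCl
Reagents that add atoms: mCPBA (3-chloroperoxybenzoic acid), O=C(OO)c1cccc(Cl)c1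
Why: Second Baeyer–Villiger oxidation with the same aryl-over-hydride migratory preference; the oxidation-sensitive phenol is released only after the peracid has been washed out.

**Step 5**
Reactants: 8 2,3,4,5-tetramethoxyphenol
Product: 10 1-(2-hydroxy-3,4,5,6-tetramethoxyphenyl)ethan-1-one, via 2,3,4,5-tetramethoxyphenyl acetate 9 (not isolated)
Conditions: Ac2O (2 equiv), BF3·OEt2 (4 equiv), 70 °C, 2 h; then H2O, 60 °C, 30 min
Reagents that add atoms: acetic anhydride, CC(=O)OC(C)=O
Why: O-acetylation followed by BF3-promoted Fries rearrangement (Friedel–Crafts acylation) can place the acetyl group only on the single free ring carbon, which lies ortho to the OH.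

**Step 6**
Reactants: 11 2,4-dihydroxybenzaldehyde
Product: 12 2,4-bis(benzyloxy)benzaldehyde
Conditions: BnBr (2.4 equiv), K2CO3 (3 equiv), DMF, 60 °C, 6 h
Reagents that add atoms: benzyl bromide, BrCc1ccccc1
Why: Double Williamson etherification; warm DMF and excess halide also alkylate the hydrogen-bonded 2-OH, and benzyl ethers survive every later basic and oxidative step.

**Step 7**
Reactants: 10 1-(2-hydroxy-3,4,5,6-tetramethoxyphenyl)ethan-1-one; 12 2,4-bis(benzyloxy)benzaldehyde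
Product: 14 (E)-3-[2,4-bis(benzyloxy)phenyl]-1-(2-hydroxy-3,4,5,6-tetramethoxyphenyl)prop-2-en-1-one, via beta-hydroxy ketone 13 (not isolated)
Conditions: KOH (50% aq, 12 equiv), EtOH–THF 3:1, rt, 48–72 h; cold 1 M HCl
Reagents that add atoms: none
Why: Claisen–Schmidt crossed aldol condensation in which only 10 can enolise and 12 is the only non-enolisable electrophile; E1cB loss of water from racemic 13 gives the thermodynamically preferred E-enone.

**Step 8**
Reactants: 14 (E)-3-[2,4-bis(benzyloxy)phenyl]-1-(2-hydroxy-3,4,5,6-tetramethoxyphenyl)prop-2-en-1-one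
Product: 16 2-[2,4-bis(benzyloxy)phenyl]-5,6,7,8-tetramethoxy-4H-chromen-4-one, via flavanone 15 (not isolated)
Conditions: I2 (10 mol%), DMSO, 120 °C, 3 h
Reagents that add atoms: none
Why: Oxa-Michael closure of ring C to racemic flavanone 15, then iodine-catalysed dehydrogenation with DMSO as terminal oxidant, gives the aromatic pyranone and erases the transient C2 stereocentre.

**Step 9**
Reactants: 16 2-[2,4-bis(benzyloxy)phenyl]-5,6,7,8-tetramethoxy-4H-chromen-4-one
Product: 18 2-[2,4-bis(benzyloxy)phenyl]-3-hydroxy-5,6,7,8-tetramethoxy-4H-chromen-4-one, via flavone 2,3-epoxide 17 (not isolated)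
Conditions: DMDO (3 equiv, pre-made ca. 0.08 M solution in acetone), CH2Cl2, 0 °C to rt, 24 h; then p-TsOH·H2O (10 mol%), CH2Cl2, rt, 1 h
Reagents that add atoms: dimethyldioxirane, CC1(C)OO1
Why: Neutral electrophilic epoxidation of the enol-ether-like C2=C3 bond gives racemic epoxide 17, and acid-catalysed opening at the cation-stabilised C2 with loss of H-3 re-aromatises it to the achiral flavonol.

**Step 10**
Reactants: 18 2-[2,4-bis(benzyloxy)phenyl]-3-hydroxy-5,6,7,8-tetramethoxy-4H-chromen-4-one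
Product: 19 2-[2,4-bis(benzyloxy)phenyl]-3,5,6,7,8-pentamethoxy-4H-chromen-4-one
Conditions: MeI (2 equiv), K2CO3 (2.5 equiv), acetone, reflux, 6 h
Reagents that add atoms: iodomethane, CI
Why: Williamson etherification of the acidic 3-OH, which is the only free hydroxyl in the molecule.

**Step 11**
Reactants: 19 2-[2,4-bis(benzyloxy)phenyl]-3,5,6,7,8-pentamethoxy-4H-chromen-4-one
Product: 20 2-[2,4-bis(benzyloxy)phenyl]-5-hydroxy-3,6,7,8-tetramethoxy-4H-chromen-4-one
Conditions: AlCl3 (5 equiv), MeCN, 60 °C, 1.5 h; then 2% aq HCl, 60 °C, 20 min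
Reagents that add atoms: none
Why: Chelation-controlled Lewis-acid ether cleavage, in which AlCl3 sits in a six-membered chelate between the C4 carbonyl and the peri 5-OMe, so chloride removes that methyl (SN2) faster than the 3-OMe or the non-chelated ethers, while MeCN tempers the Lewis acid enough to spare the benzyl ethers.

**Step 12**
Reactants: 20 2-[2,4-bis(benzyloxy)phenyl]-5-hydroxy-3,6,7,8-tetramethoxy-4H-chromen-4-one
Product: 21 2-(2,4-dihydroxyphenyl)-5-hydroxy-3,6,7,8-tetramethoxy-4H-chromen-4-one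
Conditions: H2 (1 atm), 10% Pd/C, EtOAc–MeOH 1:1, rt, 3 h
Reagents that add atoms: none
Why: Catalytic hydrogenolysis cleaves only the two benzylic C–O bonds; the aryl methyl ethers and the tetrasubstituted vinylogous-ester C2=C3 bond are inert at 1 atm, and no stereocentre exists in the product.

**Compound list**
1 | 2,3,4-trimethoxybenzaldehyde | COc1ccc(C=O)c(OC)c1OC | starting material
2 | 2,3,4-trimethoxyphenyl formate | COc1ccc(OC=O)c(OC)c1OC | intermediate
3 | 2,3,4-trimethoxyphenol | COc1ccc(O)c(OC)c1OC | intermediate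
4 | 1,2,3,4-tetramethoxybenzene | COc1ccc(OC)c(OC)c1OC | intermediate
5 | 2,3,4,5-tetramethoxyphenyllithium | [Li]c1cc(OC)c(OC)c(OC)c1OC | intermediate
6 | 2,3,4,5-tetramethoxybenzaldehyde | COc1cc(C=O)c(OC)c(OC)c1OC | intermediate
7 | 2,3,4,5-tetramethoxyphenyl formate | COc1cc(OC=O)c(OC)c(OC)c1OC | intermediate
8 | 2,3,4,5-tetramethoxyphenol | COc1cc(O)c(OC)c(OC)c1OC | intermediate
9 | 2,3,4,5-tetramethoxyphenyl acetate | COc1cc(OC(C)=O)c(OC)c(OC)c1OC | intermediate
10 | 1-(2-hydroxy-3,4,5,6-tetramethoxyphenyl)ethan-1-one | CC(=O)c1c(O)c(OC)c(OC)c(OC)c1OC | intermediate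
11 | 2,4-dihydroxybenzaldehyde | O=Cc1ccc(O)cc1O | starting material
12 | 2,4-bis(benzyloxy)benzaldehyde | O=Cc1ccc(OCc2ccccc2)cc1OCc1ccccc1 | intermediate
13 | 3-[2,4-bis(benzyloxy)phenyl]-3-hydroxy-1-(2-hydroxy-3,4,5,6-tetramethoxyphenyl)propan-1-one (racemic aldol adduct) | O=C(CC(O)c1ccc(OCc2ccccc2)cc1OCc1ccccc1)c1c(O)c(OC)c(OC)c(OC)c1OC | intermediate
14 | (E)-3-[2,4-bis(benzyloxy)phenyl]-1-(2-hydroxy-3,4,5,6-tetramethoxyphenyl)prop-2-en-1-one | O=C(/C=C/c1ccc(OCc2ccccc2)cc1OCc1ccccc1)c1c(O)c(OC)c(OC)c(OC)c1OC | intermediate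
15 | 2-[2,4-bis(benzyloxy)phenyl]-5,6,7,8-tetramethoxychroman-4-one (racemic flavanone) | O=C1CC(c2ccc(OCc3ccccc3)cc2OCc2ccccc2)Oc2c(OC)c(OC)c(OC)c(OC)c21 | intermediate
16 | 2-[2,4-bis(benzyloxy)phenyl]-5,6,7,8-tetramethoxy-4H-chromen-4-one | O=c1cc(-c2ccc(OCc3ccccc3)cc2OCc2ccccc2)oc2c(OC)c(OC)c(OC)c(OC)c12 | intermediate
17 | 2,3-epoxide of 16: 1a-[2,4-bis(benzyloxy)phenyl]-3,4,5,6-tetramethoxy-1a,7a-dihydro-7H-oxireno[2,3-b]chromen-7-one (racemic) | O=C1C2OC2(c2ccc(OCc3ccccc3)cc2OCc2ccccc2)Oc2c(OC)c(OC)c(OC)c(OC)c21 | intermediate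
18 | 2-[2,4-bis(benzyloxy)phenyl]-3-hydroxy-5,6,7,8-tetramethoxy-4H-chromen-4-one | O=c1c(O)c(-c2ccc(OCc3ccccc3)cc2OCc2ccccc2)oc2c(OC)c(OC)c(OC)c(OC)c12 | intermediate
19 | 2-[2,4-bis(benzyloxy)phenyl]-3,5,6,7,8-pentamethoxy-4H-chromen-4-one | COc1c(-c2ccc(OCc3ccccc3)cc2OCc2ccccc2)oc2c(OC)c(OC)c(OC)c(OC)c2c1=O | intermediate
20 | 2-[2,4-bis(benzyloxy)phenyl]-5-hydroxy-3,6,7,8-tetramethoxy-4H-chromen-4-one | COc1c(-c2ccc(OCc3ccccc3)cc2OCc2ccccc2)oc2c(OC)c(OC)c(OC)c(O)c2c1=O | intermediate
21 | 5,2',4'-trihydroxy-3,6,7,8-tetramethoxyflavone (achiral) | COc1c(OC)c(O)c2c(=O)c(OC)c(-c3ccc(O)cc3O)oc2c1OC | target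

**Step count**
- Total steps: 12.
- Longest linear sequence: 11 (steps 1–5, then 7–12).

**The three steps most likely to fail**

**Step 7 (aldol condensation).** Ketone 10 carries two ortho substituents, and aldehyde 12 is deactivated by two alkoxy donors, so conversion may stall.
- The fallback sets out from 10 and joins the fragments one oxidation level higher by a crossed Claisen condensation.
- Bought methyl 2,4-dihydroxybenzoate F1 is benzylated (BnBr, K2CO3, DMF) to methyl 2,4-bis(benzyloxy)benzoate F2.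
- Ketone 10 is treated with LiHMDS (3 equiv, THF, −78 °C to reflux) and F2 to give 1-[2,4-bis(benzyloxy)phenyl]-3-(2-hydroxy-3,4,5,6-tetramethoxyphenyl)propane-1,3-dione F3.
- Catalytic p-TsOH in hot toluene cyclodehydrates F3. This comes back to the route at flavone 16 and also bypasses step 8.

**Step 9 (DMDO hydroxylation).** The C2=C3 bond is electron-poor and shielded by the twisted 2'-benzyloxyaryl group, and the benzylic C–H bonds and electron-rich rings can compete for the oxidant.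
- The fallback sets out from 16 and replaces electrophilic oxidation by anion chemistry.
- LDA (THF, −78 °C) gives 3-lithio-2-[2,4-bis(benzyloxy)phenyl]-5,6,7,8-tetramethoxychromen-4-one F4.
- B(OMe)3 traps F4 as the lithium trimethoxy(flavon-3-yl)borate F5.
- H2O2/AcOH oxidises the C–B bond, which comes back to the route at flavonol 18.

**Step 11 (selective 5-O-demethylation).** The 3-OMe, the 6-OMe next to the new aluminium phenoxide, and the benzyl ethers are all possible side targets.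
- The fallback sets out from 16 and moves the demethylation to a stage where no 3-OMe exists.
- AlCl3/MeCN converts 16 into 2-[2,4-bis(benzyloxy)phenyl]-5-hydroxy-6,7,8-trimethoxychromen-4-one F6.
- Excess BnBr, K2CO3 and DMF at 70 °C give 5-(benzyloxy)-2-[2,4-bis(benzyloxy)phenyl]-6,7,8-trimethoxychromen-4-one F7. This step also restores any benzyl ether lost in the previous one.
- DMDO gives the 2,3-epoxide of the tribenzyl flavone F8, which catalytic p-TsOH opens to 5-(benzyloxy)-2-[2,4-bis(benzyloxy)phenyl]-3-hydroxy-6,7,8-trimethoxychromen-4-one F9.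
- MeI/K2CO3 gives 5-(benzyloxy)-2-[2,4-bis(benzyloxy)phenyl]-3,6,7,8-tetramethoxychromen-4-one F10.
- One hydrogenolysis (H2, Pd/C) removes all three benzyl groups, which comes back to the route at target 21.

**Further compounds**
F1 | step 7 | methyl 2,4-dihydroxybenzoate (bought) | COC(=O)c1ccc(O)cc1O
F2 | step 7 | methyl 2,4-bis(benzyloxy)benzoate | COC(=O)c1ccc(OCc2ccccc2)cc1OCc1ccccc1
F3 | step 7 | 1-[2,4-bis(benzyloxy)phenyl]-3-(2-hydroxy-3,4,5,6-tetramethoxyphenyl)propane-1,3-dione | O=C(CC(=O)c1ccc(OCc2ccccc2)cc1OCc1ccccc1)c1c(O)c(OC)c(OC)c(OC)c1OC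
F4 | step 9 | 3-lithio-2-[2,4-bis(benzyloxy)phenyl]-5,6,7,8-tetramethoxychromen-4-one | [Li]c1c(-c2ccc(OCc3ccccc3)cc2OCc2ccccc2)oc2c(OC)c(OC)c(OC)c(OC)c2c1=O
F5 | step 9 | lithium trimethoxy(flavon-3-yl)borate derived from F4 | [Li+].CO[B-](OC)(OC)c1c(-c2ccc(OCc3ccccc3)cc2OCc2ccccc2)oc2c(OC)c(OC)c(OC)c(OC)c2c1=O
F6 | step 11 | 2-[2,4-bis(benzyloxy)phenyl]-5-hydroxy-6,7,8-trimethoxychromen-4-one | O=c1cc(-c2ccc(OCc3ccccc3)cc2OCc2ccccc2)oc2c(OC)c(OC)c(OC)c(O)c12
F7 | step 11 | 5-(benzyloxy)-2-[2,4-bis(benzyloxy)phenyl]-6,7,8-trimethoxychromen-4-one | O=c1cc(-c2ccc(OCc3ccccc3)cc2OCc2ccccc2)oc2c(OC)c(OC)c(OC)c(OCc3ccccc3)c12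
F8 | step 11 | 2,3-epoxide of the tribenzyl flavone F7 (racemic) | O=C1C2OC2(c2ccc(OCc3ccccc3)cc2OCc2ccccc2)Oc2c(OC)c(OC)c(OC)c(OCc3ccccc3)c21
F9 | step 11 | 5-(benzyloxy)-2-[2,4-bis(benzyloxy)phenyl]-3-hydroxy-6,7,8-trimethoxychromen-4-one | O=c1c(O)c(-c2ccc(OCc3ccccc3)cc2OCc2ccccc2)oc2c(OC)c(OC)c(OC)c(OCc3ccccc3)c12
F10 | step 11 | 5-(benzyloxy)-2-[2,4-bis(benzyloxy)phenyl]-3,6,7,8-tetramethoxychromen-4-one | COc1c(-c2ccc(OCc3ccccc3)cc2OCc2ccccc2)oc2c(OC)c(OC)c(OC)c(OCc3ccccc3)c2c1=O
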